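## Retrosynthetic overview

1. The acid comes from the aldehyde of a Diels–Alder adduct. Ring A is made last, by a catalyst-controlled exo Diels–Alder reaction of a 1-vinylcyclohexene (ring B) with methacrolein. This forms C2–C3 and C4–C5, sets C4 and C5, and places the Δ1(10) alkene.
2. The diene comes from Stille vinylation of a ring-B enol triflate. The 13-OH/14,15-diacetate unit comes from an E-allylic alcohol by asymmetric epoxidation and opening at C13 with inversion. The allylic alcohol comes from a C13 methyl ketone by Horner–Wadsworth–Emmons olefination.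
3. The methyl ketone with C8 and C9 set comes from 2,3-dimethylcyclohex-2-enone and methyl vinyl ketone by a new aminocatalytic hydride/Michael cascade.
4. Ring order: ring B is the bought carbocycle; ring A is closed in step 9.

Assumption: atoms are numbered as in the halimane skeleton (target = 4S,5S,8R,9S,13R,14S); in step 1 the catalyst antipode that leads to ketone 4 is assigned by a test run; the catalyst antipode in step 9 is named from the facial model given there, and the mirror-image catalyst is used if a test run shows the opposite sense.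

## Route

Step 1
Reactants: 1 2,3-dimethylcyclohex-2-en-1-one; 2 methyl vinyl ketone (but-3-en-2-one)
Product: 4 (2S,3R)-2,3-dimethyl-2-(3-oxobutyl)cyclohexan-1-one, via (3R)-2,3-dimethylcyclohexan-1-one 3 (not isolated)
Conditions: tert-butyl valinate·TRIP (20 mol%; whichever enantiomer of the matched salt leads to the 3R ketone), Hantzsch ester (1.1 equiv), Bu2O, 60 °C; then 2 (3 equiv), 40 °C
Reagents that add atoms: none
Why: Proposed new method: the primary-amine salt condenses with the tetrasubstituted enone to an N–H iminium ion, the Hantzsch ester delivers hydride to the Si face of C3 inside the chiral ion pair (sets C8, 3R), and the tetrasubstituted secondary enamine so formed (or re-formed from the imine of 3) adds to 2 in an aza-ene-like Michael addition at the more substituted carbon anti to the new 3-methyl group (forms C9–C11 and the C9 quaternary centre) before hydrolysis frees the catalyst; the closest known reaction types are the iminium transfer hydrogenation of cyclic enones, the iminium–enamine hydride/electrophile cascades of enals, and Michael additions of secondary enamines of 2-substituted cyclohexanones.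

Step 2
Reactants: 4 (2S,3R)-2,3-dimethyl-2-(3-oxobutyl)cyclohexan-1-one; 5 triethyl phosphonoacetate
Product: 6 ethyl (2E)-5-[(1S,2R)-1,2-dimethyl-6-oxocyclohexyl]-3-methylpent-2-enoate
Conditions: NaH, 5 (1.3 equiv), THF, 0 → 50 °C; E isomer separated by chromatography (E:Z about 5:1 expected)
Reagents that add atoms: none
Why: Horner–Wadsworth–Emmons olefination occurs only at the unhindered methyl ketone (the ring ketone is flanked by a quaternary carbon) and gives mainly the E trisubstituted enoate without touching a stereocentre.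

Step 3
Reactants: 6 ethyl (2E)-5-[(1S,2R)-1,2-dimethyl-6-oxocyclohexyl]-3-methylpent-2-enoate
Product: 8 (5R,6S)-6-[(3E)-5-ethoxy-3-methyl-5-oxopent-3-en-1-yl]-5,6-dimethylcyclohex-1-en-1-yl trifluoromethanesulfonate, via ring potassium enolate 7 (not isolated)
Conditions: KHMDS (1.05 equiv), THF, −78 °C; then PhNTf2, −78 → 0 °C
Reagents that add atoms: N-phenylbis(trifluoromethanesulfonimide) O=S(=O)(N(c1ccccc1)S(=O)(=O)C(F)(F)F)C(F)(F)F
Why: Kinetic ketone deprotonation can only go toward C5 because C9 is quaternary, so enolate O-triflation gives a single enol triflate regioisomer.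

Step 4
Reactants: 8 (5R,6S)-6-[(3E)-5-ethoxy-3-methyl-5-oxopent-3-en-1-yl]-5,6-dimethylcyclohex-1-en-1-yl trifluoromethanesulfonate
Product: 9 (5R,6S)-6-[(3E)-5-hydroxy-3-methylpent-3-en-1-yl]-5,6-dimethylcyclohex-1-en-1-yl trifluoromethanesulfonate
Conditions: DIBAL-H (2.5 equiv), CH2Cl2, −78 °C; Rochelle salt work-up
Reagents that add atoms: none
Why: DIBAL-H 1,2-reduction of the conjugated ester gives the E-allylic alcohol at −78 °C, where the vinyl triflate is inert.

Step 5
Reactants: 9 (5R,6S)-6-[(3E)-5-hydroxy-3-methylpent-3-en-1-yl]-5,6-dimethylcyclohex-1-en-1-yl trifluoromethanesulfonate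
Product: 10 (5R,6S)-6-{2-[(2S,3S)-3-(hydroxymethyl)-2-methyloxiran-2-yl]ethyl}-5,6-dimethylcyclohex-1-en-1-yl trifluoromethanesulfonate
Conditions: Ti(OiPr)4 (10 mol%), L-(+)-diethyl tartrate (12 mol%), tBuOOH, 4 Å MS, CH2Cl2, −20 °C
Reagents that add atoms: tert-butyl hydroperoxide CC(C)(C)OO
Why: Sharpless asymmetric epoxidation is directed by the allylic hydroxyl (the electron-poor enol triflate does not react), and L-(+)-tartrate gives the (2S,3S)-epoxy alcohol, i.e. 13S,14S, under reagent control.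

Step 6
Reactants: 10 (5R,6S)-6-{2-[(2S,3S)-3-(hydroxymethyl)-2-methyloxiran-2-yl]ethyl}-5,6-dimethylcyclohex-1-en-1-yl trifluoromethanesulfonate
Product: 11 (5R,6S)-5,6-dimethyl-6-[(3R,4S)-3,4,5-trihydroxy-3-methylpentyl]cyclohex-1-en-1-yl trifluoromethanesulfonate
Conditions: HClO4 (cat.), THF/H2O 3:1, 0 °C → rt
Reagents that add atoms: water O
Why: Acid-catalysed epoxide hydrolysis: water opens the protonated trisubstituted epoxide at the tertiary carbon C13 with inversion (borderline SN2) while C14 keeps its oxygen, giving the anti (13R,14S) triol.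

Step 7
Reactants: 11 (5R,6S)-5,6-dimethyl-6-[(3R,4S)-3,4,5-trihydroxy-3-methylpentyl]cyclohex-1-en-1-yl trifluoromethanesulfonate
Product: 13 (2S,3R)-5-[(1S,6R)-1,6-dimethyl-2-(trifluoromethanesulfonyloxy)cyclohex-2-en-1-yl]-3-methyl-3-(trimethylsilyloxy)pentane-1,2-diyl diacetate, via diacetate alcohol 12 (not isolated)
Conditions: Ac2O (2.2 equiv), pyridine, DMAP (2 mol%), CH2Cl2, 0 °C; then N-(trimethylsilyl)imidazole (4 equiv), rt
Reagents that add atoms: acetic anhydride CC(=O)OC(C)=O; N-(trimethylsilyl)imidazole C[Si](C)(C)n1ccnc1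
Why: Selective O-acetylation esterifies only the primary and secondary hydroxyls, and the hindered tertiary hydroxyl is then capped in the same flask by silyl transfer so that it cannot quench the Lewis acid of step 9.

Step 8
Reactants: 13 (2S,3R)-5-[(1S,6R)-1,6-dimethyl-2-(trifluoromethanesulfonyloxy)cyclohex-2-en-1-yl]-3-methyl-3-(trimethylsilyloxy)pentane-1,2-diyl diacetate; 14 tributyl(vinyl)stannane
Product: 15 (2S,3R)-5-[(1S,6R)-2-ethenyl-1,6-dimethylcyclohex-2-en-1-yl]-3-methyl-3-(trimethylsilyloxy)pentane-1,2-diyl diacetate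
Conditions: Pd(PPh3)4 (5 mol%), LiCl (3 equiv), THF, 65 °C
Reagents that add atoms: none
Why: Stille cross-coupling of the vinyl triflate (LiCl-assisted) installs the vinyl group under neutral conditions and keeps the ring double bond in place, giving the 1-vinylcyclohexene diene.

Step 9
Reactants: 15 (2S,3R)-5-[(1S,6R)-2-ethenyl-1,6-dimethylcyclohex-2-en-1-yl]-3-methyl-3-(trimethylsilyloxy)pentane-1,2-diyl diacetate; 16 methacrolein (2-methylprop-2-enal)
Product: 17 (2S,3R)-5-[(1S,2R,4aS,5S)-5-formyl-1,2,5-trimethyl-1,2,3,4,4a,5,6,7-octahydronaphthalen-1-yl]-3-methyl-3-(trimethylsilyloxy)pentane-1,2-diyl diacetate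
Conditions: (S)-B-(o-tolyl)-diphenylprolinol oxazaborolidine + Tf2NH (20 mol% each), 16 (5 equiv), CH2Cl2, −78 → −40 °C
Reagents that add atoms: none
Why: Catalytic enantioselective Diels–Alder reaction: the chiral oxazaborolidinium ion binds methacrolein s-trans and exposes its Cα-Re face, the unsubstituted vinyl terminus C2 bonds first to the β-carbon (ortho regiochemistry), and the formyl group sits exo (methyl endo, away from quaternary C9), so C4 (S) and C5 (S, H cis to CHO) are set under catalyst control on the diene face anti to the C9 side chain and the cycloaddition itself places the Δ1(10) alkene.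

Step 10
Reactants: 17 (2S,3R)-5-[(1S,2R,4aS,5S)-5-formyl-1,2,5-trimethyl-1,2,3,4,4a,5,6,7-octahydronaphthalen-1-yl]-3-methyl-3-(trimethylsilyloxy)pentane-1,2-diyl diacetate
Product: 19 (1S,5S,6R,8aS)-5-[(3R,4S)-4,5-bis(acetyloxy)-3-hydroxy-3-methylpentyl]-1,5,6-trimethyl-1,2,3,5,6,7,8,8a-octahydronaphthalene-1-carboxylic acid (CNP0224606.1), via silyl ether acid 18 (not isolated)
Conditions: NaClO2, NaH2PO4, 2-methyl-2-butene, tBuOH/H2O, 0 °C → rt; then 1 M HCl, THF, rt
Reagents that add atoms: sodium chlorite [Na+].[O-]Cl=O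
Why: Pinnick oxidation converts the neopentyl aldehyde into the acid without touching the trisubstituted alkene (hypochlorite is scavenged) or the acetates, and dilute acid then hydrolyses the tertiary TMS ether.

## Compound list

1 | 2,3-dimethylcyclohex-2-en-1-one | CC1=C(C)C(=O)CCC1 | starting material
2 | methyl vinyl ketone (but-3-en-2-one) | CC(=O)C=C | starting material
3 | (3R)-2,3-dimethylcyclohexan-1-one (C2 epimers, held as catalyst imine/enamine) | CC1C(=O)CCC[C@H]1C | intermediate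
4 | (2S,3R)-2,3-dimethyl-2-(3-oxobutyl)cyclohexan-1-one | CC(=O)CC[C@]1(C)C(=O)CCC[C@H]1C | intermediate
5 | triethyl phosphonoacetate | CCOC(=O)CP(=O)(OCC)OCC | starting material
6 | ethyl (2E)-5-[(1S,2R)-1,2-dimethyl-6-oxocyclohexyl]-3-methylpent-2-enoate | CCOC(=O)/C=C(\C)CC[C@]1(C)C(=O)CCC[C@H]1C | intermediate
7 | potassium (5R,6S)-6-[(3E)-5-ethoxy-3-methyl-5-oxopent-3-en-1-yl]-5,6-dimethylcyclohex-1-en-1-olate | CCOC(=O)/C=C(\C)CC[C@]1(C)C([O-])=CCC[C@H]1C.[K+] | intermediate
8 | (5R,6S)-6-[(3E)-5-ethoxy-3-methyl-5-oxopent-3-en-1-yl]-5,6-dimethylcyclohex-1-en-1-yl trifluoromethanesulfonate | CCOC(=O)/C=C(\C)CC[C@]1(C)C(OS(=O)(=O)C(F)(F)F)=CCC[C@H]1C | intermediate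
9 | (5R,6S)-6-[(3E)-5-hydroxy-3-methylpent-3-en-1-yl]-5,6-dimethylcyclohex-1-en-1-yl trifluoromethanesulfonate | OC/C=C(\C)CC[C@]1(C)C(OS(=O)(=O)C(F)(F)F)=CCC[C@H]1C | intermediate
10 | (5R,6S)-6-{2-[(2S,3S)-3-(hydroxymethyl)-2-methyloxiran-2-yl]ethyl}-5,6-dimethylcyclohex-1-en-1-yl trifluoromethanesulfonate | OC[C@@H]1O[C@@]1(C)CC[C@]2(C)C(OS(=O)(=O)C(F)(F)F)=CCC[C@H]2C | intermediate
11 | (5R,6S)-5,6-dimethyl-6-[(3R,4S)-3,4,5-trihydroxy-3-methylpentyl]cyclohex-1-en-1-yl trifluoromethanesulfonate | OC[C@H](O)[C@](C)(O)CC[C@]1(C)C(OS(=O)(=O)C(F)(F)F)=CCC[C@H]1C | intermediate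
12 | (2S,3R)-5-[(1S,6R)-1,6-dimethyl-2-(trifluoromethanesulfonyloxy)cyclohex-2-en-1-yl]-3-hydroxy-3-methylpentane-1,2-diyl diacetate | CC(=O)OC[C@H](OC(C)=O)[C@](C)(O)CC[C@]1(C)C(OS(=O)(=O)C(F)(F)F)=CCC[C@H]1C | intermediate
13 | (2S,3R)-5-[(1S,6R)-1,6-dimethyl-2-(trifluoromethanesulfonyloxy)cyclohex-2-en-1-yl]-3-methyl-3-(trimethylsilyloxy)pentane-1,2-diyl diacetate | CC(=O)OC[C@H](OC(C)=O)[C@](C)(O[Si](C)(C)C)CC[C@]1(C)C(OS(=O)(=O)C(F)(F)F)=CCC[C@H]1C | intermediate
14 | tributyl(vinyl)stannane | C=C[Sn](CCCC)(CCCC)CCCC | starting material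
15 | (2S,3R)-5-[(1S,6R)-2-ethenyl-1,6-dimethylcyclohex-2-en-1-yl]-3-methyl-3-(trimethylsilyloxy)pentane-1,2-diyl diacetate | CC(=O)OC[C@H](OC(C)=O)[C@](C)(O[Si](C)(C)C)CC[C@]1(C)C(C=C)=CCC[C@H]1C | intermediate
16 | methacrolein (2-methylprop-2-enal) | CC(=C)C=O | starting material
17 | (2S,3R)-5-[(1S,2R,4aS,5S)-5-formyl-1,2,5-trimethyl-1,2,3,4,4a,5,6,7-octahydronaphthalen-1-yl]-3-methyl-3-(trimethylsilyloxy)pentane-1,2-diyl diacetate | CC(=O)OC[C@H](OC(C)=O)[C@](C)(O[Si](C)(C)C)CC[C@]1(C)C2=CCC[C@](C)(C=O)[C@H]2CC[C@H]1C | intermediate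
18 | (1S,5S,6R,8aS)-5-[(3R,4S)-4,5-bis(acetyloxy)-3-methyl-3-(trimethylsilyloxy)pentyl]-1,5,6-trimethyl-1,2,3,5,6,7,8,8a-octahydronaphthalene-1-carboxylic acid | CC(=O)OC[C@H](OC(C)=O)[C@](C)(O[Si](C)(C)C)CC[C@]1(C)C2=CCC[C@](C)(C(=O)O)[C@H]2CC[C@H]1C | intermediate
19 | (1S,5S,6R,8aS)-5-[(3R,4S)-4,5-bis(acetyloxy)-3-hydroxy-3-methylpentyl]-1,5,6-trimethyl-1,2,3,5,6,7,8,8a-octahydronaphthalene-1-carboxylic acid (CNP0224606.1) | CC(=O)OC[C@H](OC(C)=O)[C@](C)(O)CC[C@]1(C)C2=CCC[C@](C)(C(=O)O)[C@H]2CC[C@H]1C | target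

## Step count and risks

Total steps: 10. Longest linear sequence: 10 (1 → 19; compounds 2, 5, 14 and 16 are bought).

**Step 1 (the proposed new cascade).** It can fail in three ways: low enantioselectivity in hydride transfer to a tetrasubstituted iminium ion, competing reduction of 2 by leftover Hantzsch ester, and amine-catalysed aldol closure of 4 to an octalone. The fallback uses known reactions only, sets out from 1 and comes back at 4. Enone 1 is reduced with (S)-Me-CBS and catecholborane (CBS reduction, alkenyl carbon as the large group) to (1R)-2,3-dimethylcyclohex-2-en-1-ol F1. Hydroxyl-directed hydrogenation with Crabtree's catalyst adds hydrogen syn to the OH and gives (1R,2R,3R)-2,3-dimethylcyclohexan-1-ol F2, which fixes C8. Dess–Martin oxidation gives ketone 3, now isolated. Condensation with benzylamine gives the N-benzyl imine of (3R)-2,3-dimethylcyclohexan-1-one F3, which adds to 2 through its more substituted secondary enamine, anti to the 3-methyl group. Aqueous acetic acid then releases 4.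

**Step 6 (epoxide opening at a tertiary centre).** Partial SN1 character would erode the C13 configuration, and hydride shift or elimination could compete. The fallback moves the inversion to the secondary carbon with two clean SN2 events; it sets out from 9 and comes back at 15. Stille coupling of 9 with 14 gives (2E)-5-[(1S,6R)-2-ethenyl-1,6-dimethylcyclohex-2-en-1-yl]-3-methylpent-2-en-1-ol F4. Sharpless epoxidation with D-(−)-diethyl tartrate gives the antipodal (2R,3R)-epoxy alcohol F5. Aqueous NaOH in tert-butanol at 75 °C (Payne rearrangement, then hydroxide opening of the terminal epoxide at C15) inverts C14 and keeps C13, giving the (2S,3R)-diene triol F6. Acetylation gives the diacetate alcohol F7, and silylation as in step 7 returns 15. The base-stable diene replaces the triflate, which would not survive hot hydroxide.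

**Step 9 (Diels–Alder on the functionalised chiral diene).**
- Risks: the catalyst must override whatever facial bias the C8/C9 centres impose; exo selectivity and ortho regiochemistry are inferred from simpler dienes; the two acetates and the TMS ether may slow or partly quench the boron Lewis acid.
- Scope of the fallback: it removes the functional-group problem and lets the C5 epimer be separated early, but it uses the same cycloaddition, so it does not cure an intrinsic facial mismatch. It sets out from 8 and comes back at 19, with ring A built before the side chain is oxidised and the acid carried as an allyl ester.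
- Sequence:
  - Stille coupling of 8 with 14 gives the diene ester F8.
  - The same oxazaborolidinium-catalysed cycloaddition with 16, now on a substrate carrying only an ester, gives the aldehyde ester F9.
  - Pinnick oxidation gives the acid ester F10.
  - Allyl bromide and K2CO3 in DMF give the allyl ester F11.
  - DIBAL-H at −78 °C reduces only the unhindered enoate, giving the allylic alcohol F12.
  - Sharpless epoxidation with L-(+)-diethyl tartrate gives the epoxy alcohol F13.
  - Dilute HClO4 gives the triol F14.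
  - Ac2O in pyridine gives the diacetate allyl ester F15.
  - Pd(PPh3)4 with morpholine removes the allyl group and gives 19.

## Further compounds

F1 | step 1 | (1R)-2,3-dimethylcyclohex-2-en-1-ol | CC1=C(C)[C@H](O)CCC1
F2 | step 1 | (1R,2R,3R)-2,3-dimethylcyclohexan-1-ol | O[C@@H]1CCC[C@@H](C)[C@H]1C
F3 | step 1 | N-benzyl imine of (3R)-2,3-dimethylcyclohexan-1-one | CC1C(=NCc2ccccc2)CCC[C@H]1C
F4 | step 6 | (2E)-5-[(1S,6R)-2-ethenyl-1,6-dimethylcyclohex-2-en-1-yl]-3-methylpent-2-en-1-ol | OC/C=C(\C)CC[C@]1(C)C(C=C)=CCC[C@H]1C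
F5 | step 6 | [(2R,3R)-3-{2-[(1S,6R)-2-ethenyl-1,6-dimethylcyclohex-2-en-1-yl]ethyl}-3-methyloxiran-2-yl]methanol | OC[C@H]1O[C@]1(C)CC[C@]2(C)C(C=C)=CCC[C@H]2C
F6 | step 6 | (2S,3R)-5-[(1S,6R)-2-ethenyl-1,6-dimethylcyclohex-2-en-1-yl]-3-methylpentane-1,2,3-triol | OC[C@H](O)[C@](C)(O)CC[C@]1(C)C(C=C)=CCC[C@H]1C
F7 | step 6 | (2S,3R)-5-[(1S,6R)-2-ethenyl-1,6-dimethylcyclohex-2-en-1-yl]-3-hydroxy-3-methylpentane-1,2-diyl diacetate | CC(=O)OC[C@H](OC(C)=O)[C@](C)(O)CC[C@]1(C)C(C=C)=CCC[C@H]1C
F8 | step 9 | ethyl (2E)-5-[(1S,6R)-2-ethenyl-1,6-dimethylcyclohex-2-en-1-yl]-3-methylpent-2-enoate | CCOC(=O)/C=C(\C)CC[C@]1(C)C(C=C)=CCC[C@H]1C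
F9 | step 9 | ethyl (2E)-5-[(1S,2R,4aS,5S)-5-formyl-1,2,5-trimethyl-1,2,3,4,4a,5,6,7-octahydronaphthalen-1-yl]-3-methylpent-2-enoate | CCOC(=O)/C=C(\C)CC[C@]1(C)C2=CCC[C@](C)(C=O)[C@H]2CC[C@H]1C
F10 | step 9 | (1S,5S,6R,8aS)-5-[(3E)-5-ethoxy-3-methyl-5-oxopent-3-en-1-yl]-1,5,6-trimethyl-1,2,3,5,6,7,8,8a-octahydronaphthalene-1-carboxylic acid | CCOC(=O)/C=C(\C)CC[C@]1(C)C2=CCC[C@](C)(C(=O)O)[C@H]2CC[C@H]1C
F11 | step 9 | prop-2-en-1-yl (1S,5S,6R,8aS)-5-[(3E)-5-ethoxy-3-methyl-5-oxopent-3-en-1-yl]-1,5,6-trimethyl-1,2,3,5,6,7,8,8a-octahydronaphthalene-1-carboxylate | CCOC(=O)/C=C(\C)CC[C@]1(C)C2=CCC[C@](C)(C(=O)OCC=C)[C@H]2CC[C@H]1C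
F12 | step 9 | prop-2-en-1-yl (1S,5S,6R,8aS)-5-[(3E)-5-hydroxy-3-methylpent-3-en-1-yl]-1,5,6-trimethyl-1,2,3,5,6,7,8,8a-octahydronaphthalene-1-carboxylate | OC/C=C(\C)CC[C@]1(C)C2=CCC[C@](C)(C(=O)OCC=C)[C@H]2CC[C@H]1C
F13 | step 9 | prop-2-en-1-yl (1S,5S,6R,8aS)-5-{2-[(2S,3S)-3-(hydroxymethyl)-2-methyloxiran-2-yl]ethyl}-1,5,6-trimethyl-1,2,3,5,6,7,8,8a-octahydronaphthalene-1-carboxylate | OC[C@@H]1O[C@@]1(C)CC[C@]2(C)C3=CCC[C@](C)(C(=O)OCC=C)[C@H]3CC[C@H]2C
F14 | step 9 | prop-2-en-1-yl (1S,5S,6R,8aS)-1,5,6-trimethyl-5-[(3R,4S)-3,4,5-trihydroxy-3-methylpentyl]-1,2,3,5,6,7,8,8a-octahydronaphthalene-1-carboxylate | OC[C@H](O)[C@](C)(O)CC[C@]1(C)C2=CCC[C@](C)(C(=O)OCC=C)[C@H]2CC[C@H]1C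
F15 | step 9 | prop-2-en-1-yl (1S,5S,6R,8aS)-5-[(3R,4S)-4,5-bis(acetyloxy)-3-hydroxy-3-methylpentyl]-1,5,6-trimethyl-1,2,3,5,6,7,8,8a-octahydronaphthalene-1-carboxylate | CC(=O)OC[C@H](OC(C)=O)[C@](C)(O)CC[C@]1(C)C2=CCC[C@](C)(C(=O)OCC=C)[C@H]2CC[C@H]1C
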